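**Remark on the chemistry (assumption):** the SMILES carries no stereodescriptor and the molecule has no stereocentre or stereogenic axis. It is treated as achiral bis[3-bromo-2-(2,3-dibromo-4,5-dihydroxybenzyl)-4,5-dihydroxybenzyl] ether, C28H20Br6O9. Ring A is the inner ring: C1 bears the OCH2 carbon, C2 the CH2 to ring B, C3 Br, C4 and C5 OH, C6 H. Ring B is the outer ring: C1′ bears the CH2, C2′ and C3′ Br, C4′ and C5′ OH, C6′ H. TBS stands for tert-butyldimethylsilyl. 5-Bromovanillin is taken as the commercial starting material.

## Analysis of the target

The target is a C2-symmetric dibenzyl ether, O(CH2–ring A–CH2–ring B)2, with two identical diarylmethane halves and no stereocentre. Both rings A are pentasubstituted, and three different neighbours (CH2O at C1, benzyl at C2, Br at C3) must be placed with full regiocontrol. The feature the route is built on is that in ring A the benzylic carbon on C2 and the bromine on C3 are neighbours, with C3 lying beside the oxygen-bearing C4. Ring B carries two bromines on exactly these two positions, so ring A is ring B with the C2 bromine exchanged for a benzyl group. The molecule is therefore four copies of one 2,3-dihalo-4,5-dioxygenated C6–C1 unit about a twofold axis through the ether oxygen, which invites an aryne across C2–C3 of ring A and a two-directional assembly on the symmetric ether. The sensitive groups are four catechols (autoxidation, especially under base) and six aryl bromides (reduction, palladium insertion, halogen–metal exchange). The central bis(4-hydroxybenzyl) ether is also fragile: each CH2–O bond is para to the C4 oxygen and ionizes to a p-quinone methide type cation under Brønsted or Lewis acid, or by alkoxide loss from the C4 phenoxide. The hardest constraint is that eight phenols must be freed at the end without any reagent that cleaves this ether, which rules out methyl ether protection and BBr3.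

## Retrosynthetic reasoning

**14 to 13.** The last operation removes only eight phenol protecting groups. Silyl ethers are chosen because buffered fluoride cleaves them without ionizing the benzylic ether or touching an aryl bromide. 13 therefore already holds the full skeleton and all six bromines.

**13 to 6 and two molecules of 9 (key disconnection).** In each ring A two neighbouring bonds are cut at once, C2–CH2 and C3–Br. This leads back to an aryne across C2–C3, written for both rings as 11. The cut is made here because it reveals that rings A and B are the same unit: 11 arises from the tetrabromide 6 through the aryl Grignard 10, and the benzyl donor 9 comes from the same aldehyde as 6. Two C–C and two C–Br bonds are gained in one operation on a symmetric core, with no Lewis acid near the ether. The forward reaction must exchange one bromine on each ring of 6, eliminate to the aryne, add 9 at C2 only, and brominate the aryl Grignard 12 at C3.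

**9 to 8 to 7 to 4.** The C–Mg bond comes from a benzylic C–Cl bond by magnesium insertion, the chloride from the alcohol 7, and 7 from the aldehyde 4 by hydride reduction.

**6 to two molecules of 4.** Both C–O bonds of the ether are cut back to two aldehyde carbons. A reductive homo-etherification through the silyl ether 5 makes the symmetric core in one step and avoids the alkoxide conditions that would move aryl silyl groups.

**4 to 3 to 2 to 1.** The silyl groups are removed (4 to 3), the C5 oxygen is returned to its methyl ether (3 to 2), and the C2 bromine is removed (2 to 1). In the forward direction the methoxy group of 1 directs the second bromine para to itself, next to the first.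

## Alternatives that were turned down

**Alternative 1:** (the textbook route) Disconnection: first the ether C–O bond, then in each half the C2–CH2 bond by electrophilic aromatic substitution, all in the methyl ether series. Forward key step: AlCl3-mediated Friedel–Crafts benzylation of 3-bromo-4,5-dimethoxybenzyl acetate A2 at C2 by the cation from (2,3-dibromo-4,5-dimethoxyphenyl)methanol A1, followed by ester cleavage to the half alcohol A3. A3 and its bromide A4 are then joined by Williamson etherification to the octamethyl ether A5, and BBr3 is used last. It was turned down for three reasons: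
- The benzylic C–O bond of A2 carries the same para-methoxy group as A1 and one bromine fewer, so it should ionize at least as easily and self-condense.
- Any reagent that cleaves the eight methyl ethers of A5 also cleaves its bis(4-methoxybenzyl) ether, so the ether would have to be rebuilt on unprotected material.
- The route is linear, needs two different ring building blocks, and forms every bond of each half one at a time.

**Alternative 2:** Disconnection: the same two C2–CH2 bonds, cut on the intact symmetric ether by palladium catalysis. Forward key step: twofold Negishi coupling of the diiodide A6 with the benzylic zinc chloride A7 to give 13. It was turned down because: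
- A6 needs a third halogen pattern (iodine on C2 beside bromine on C3), made by separate halogenation of a deactivated ring, so rings A and B no longer share one precursor.
- Selectivity rests only on iodide versus bromide, yet the iodide is the most hindered C–X bond (flanked by CH2O and Br) while six C–Br bonds compete.
- It only changes the catalyst for the bond that the textbook route also forms.

**Alternative 3:** Disconnection: all benzylic C–C and C–O bonds through p-quinone methides of unprotected bromocatechols. Forward key step: acid-promoted condensation of 2,3-dibromo-4,5-dihydroxybenzyl alcohol A8 with 3-bromo-4,5-dihydroxybenzyl alcohol A9 to the half alcohol A10, then dehydrative dimerization of A10 to 14. It was turned down because: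
- A8, A9 and A10 all ionize to quinone methides, and each offers free ring carbons ortho to a hydroxyl as well as oxygen nucleophiles.
- A9 is both the better cation precursor and the better nucleophile, so self-condensation should outrun the cross-benzylation.
- Nothing in the substrates separates C-alkylation from O-alkylation, so the target would be one member of a statistical oligomer mixture.

Key step: step 7

## Route

Step 1
Reactants: 1 5-bromovanillin (3-bromo-4-hydroxy-5-methoxybenzaldehyde)
Product: 2 2,3-dibromo-4-hydroxy-5-methoxybenzaldehyde (5,6-dibromovanillin)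
Conditions: Br2 (1.2 equiv), Fe powder (cat.), AcOH, rt → 50 °C
Reagents that add atoms: bromine, BrBr
Why: Electrophilic aromatic bromination; of the two free positions the one para to the methoxy group is the more activated, while the other is squeezed between CHO and OMe, so the second bromine should enter next to the first.

Step 2
Reactants: 2 2,3-dibromo-4-hydroxy-5-methoxybenzaldehyde
Product: 3 2,3-dibromo-4,5-dihydroxybenzaldehyde
Conditions: BBr3 (2.5 equiv), CH2Cl2, −78 °C → rt; then H2O
Reagents that add atoms: none
Why: Lewis acid cleavage of an aryl methyl ether (bromide attacks the methyl group of the boron-bound ether); the neighbouring phenol gives a cyclic borate that hydrolyses on work-up, and the aldehyde and aryl bromides should be inert.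

Step 3
Reactants: 3 2,3-dibromo-4,5-dihydroxybenzaldehyde
Product: 4 2,3-dibromo-4,5-bis(tert-butyldimethylsilyloxy)benzaldehyde
Conditions: TBSCl (2.6 equiv), imidazole (5 equiv), DMF, rt → 40 °C
Reagents that add atoms: tert-butyldimethylsilyl chloride, CC(C)(C)[Si](C)(C)Cl
Why: Standard imidazole-promoted silylation of phenols; both catechol oxygens are acidic and the formyl group para to O4 aids silylation of the more hindered C4 hydroxyl.

Step 4
Reactants: 4 2,3-dibromo-4,5-bis(tert-butyldimethylsilyloxy)benzaldehyde (two molecules)
Product: 6 bis[2,3-dibromo-4,5-bis(tert-butyldimethylsilyloxy)benzyl] ether, via triethylsilyl benzyl ether 5 (not isolated)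
Conditions: Et3SiH (1.2 equiv), BiBr3 (3 mol %), MeCN, rt
Reagents that add atoms: none
Why: Lewis acid catalysed reductive homo-etherification of an aldehyde: hydrosilylation gives 5, which condenses with a second aldehyde to an oxocarbenium ion that the silane reduces. The conditions are close to neutral and aryl silyl ethers should survive them.

Step 5
Reactants: 4 2,3-dibromo-4,5-bis(tert-butyldimethylsilyloxy)benzaldehyde
Product: 7 [2,3-dibromo-4,5-bis(tert-butyldimethylsilyloxy)phenyl]methanol
Conditions: NaBH4, THF/EtOH, 0 °C
Reagents that add atoms: none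
Why: Borohydride reduction of an aryl aldehyde; short reaction at 0 °C should leave aryl silyl ethers and aryl bromides untouched.

Step 6
Reactants: 7 [2,3-dibromo-4,5-bis(tert-butyldimethylsilyloxy)phenyl]methanol
Product: 8 2,3-dibromo-4,5-bis(tert-butyldimethylsilyloxy)benzyl chloride
Conditions: PPh3, N-chlorosuccinimide, THF, 0 °C → rt
Reagents that add atoms: N-chlorosuccinimide, O=C1CCC(=O)N1Cl
Why: Appel-type chlorination through an alkoxyphosphonium ion and SN2 attack of chloride; the medium stays neutral, so the silyl ethers should survive, and the chloride is preferred over the bromide to limit Wurtz coupling in the next step.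

Step 7
Reactants: 6 bis[2,3-dibromo-4,5-bis(tert-butyldimethylsilyloxy)benzyl] ether; 8 2,3-dibromo-4,5-bis(tert-butyldimethylsilyloxy)benzyl chloride (4.5 equiv)
Product: 13 bis{3-bromo-2-[2,3-dibromo-4,5-bis(tert-butyldimethylsilyloxy)benzyl]-4,5-bis(tert-butyldimethylsilyloxy)benzyl} ether, via benzylmagnesium chloride 9 (not isolated), via twofold aryl Grignard 10 (not isolated), via twofold aryne 11 (not isolated), via twofold benzylated aryl Grignard 12 (not isolated)
Conditions: (a) 8, Mg turnings, 2-MeTHF, 0 °C; (b) 6, iPrMgCl·LiCl (2.1 equiv), THF, −30 °C; (c) solution b added over 2 h to solution a, 40 °C; (d) BrCCl2CCl2Br (excess), −40 °C → rt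
Reagents that add atoms: 1,2-dibromo-1,1,2,2-tetrachloroethane, BrC(Cl)(Cl)C(Cl)(Cl)Br
Why: Proposed new method: Halogen–magnesium exchange on each ring of 6 should occur at the C3 bromine, which is ortho to the silyloxy oxygen, to give 10; on warming, 10 loses MgBrCl across C2–C3 and the arynes written as 11 arise one ring after the other in an excess of 9. The benzylic carbon of 9 adds to C2 and magnesium returns to C3 (12), where the bromine donor replaces it, so each ring A gains its C2–CH2 bond and regains its C3–Br bond in the same flask. The closest known reaction types are the addition of Grignard reagents to arynes generated from ortho-dihaloarenes with halogen quench of the resulting aryl Grignard, and the meta-selective addition of nucleophiles to 3-alkoxy- and 3-silyloxyarynes; not yet shown are a benzylic Grignard reagent that itself carries aryl bromides and the twofold execution on one substrate. No ring is closed and no stereocentre is formed. The selectivity needed is addition at C2 and not at C3: the oxygen on C4 beside the triple bond distorts and polarizes the aryne so that the nucleophile attacks the distal carbon C2 and the carbanion develops at C3 next to oxygen, the C5 oxygen (para to C2) acts weakly in the same sense, the bulky silyloxy group shields C3, and the benzylic ether oxygen on the C1 side can guide magnesium to C2. Chemoselectivity rests on the order of events: the exchange reagent is consumed at −30 °C before 9 is met, and a benzylic Grignard reagent is a kinetically poor partner for halogen–magnesium exchange with the ring B bromides. Slow addition of 10 to an excess of 9 should keep the aryl Grignard species, each flanked by two ortho substituents, from competing for the aryne.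

Step 8
Reactants: 13 bis{3-bromo-2-[2,3-dibromo-4,5-bis(tert-butyldimethylsilyloxy)benzyl]-4,5-bis(tert-butyldimethylsilyloxy)benzyl} ether
Product: 14 bis[3-bromo-2-(2,3-dibromo-4,5-dihydroxybenzyl)-4,5-dihydroxybenzyl] ether (CNP0255526.0)
Conditions: TBAF (8.8 equiv), AcOH (10 equiv), THF, degassed, 0 °C → rt; pH 4 aqueous work-up, no alcohol solvents
Reagents that add atoms: none
Why: Fluoride attacks silicon and releases each phenol, which the acetic acid buffer protonates at once, so the C4 phenoxide should not expel the benzylic alkoxide as a p-quinone methide. The ether and the aryl bromides are inert to fluoride.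

## Compound list

1 | 5-bromovanillin (3-bromo-4-hydroxy-5-methoxybenzaldehyde) | O=Cc1cc(OC)c(O)c(Br)c1 | starting material
2 | 2,3-dibromo-4-hydroxy-5-methoxybenzaldehyde | O=Cc1cc(OC)c(O)c(Br)c1Br | intermediate
3 | 2,3-dibromo-4,5-dihydroxybenzaldehyde | O=Cc1cc(O)c(O)c(Br)c1Br | intermediate
4 | 2,3-dibromo-4,5-bis(tert-butyldimethylsilyloxy)benzaldehyde | O=Cc1cc(O[Si](C)(C)C(C)(C)C)c(O[Si](C)(C)C(C)(C)C)c(Br)c1Br | intermediate
5 | {[2,3-dibromo-4,5-bis(tert-butyldimethylsilyloxy)benzyl]oxy}triethylsilane | CC[Si](CC)(CC)OCc1cc(O[Si](C)(C)C(C)(C)C)c(O[Si](C)(C)C(C)(C)C)c(Br)c1Br | intermediate (not isolated)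
6 | bis[2,3-dibromo-4,5-bis(tert-butyldimethylsilyloxy)benzyl] ether | O(Cc1cc(O[Si](C)(C)C(C)(C)C)c(O[Si](C)(C)C(C)(C)C)c(Br)c1Br)Cc1cc(O[Si](C)(C)C(C)(C)C)c(O[Si](C)(C)C(C)(C)C)c(Br)c1Br | intermediate
7 | [2,3-dibromo-4,5-bis(tert-butyldimethylsilyloxy)phenyl]methanol | OCc1cc(O[Si](C)(C)C(C)(C)C)c(O[Si](C)(C)C(C)(C)C)c(Br)c1Br | intermediate
8 | 2,3-dibromo-4,5-bis(tert-butyldimethylsilyloxy)benzyl chloride | ClCc1cc(O[Si](C)(C)C(C)(C)C)c(O[Si](C)(C)C(C)(C)C)c(Br)c1Br | intermediate
9 | 2,3-dibromo-4,5-bis(tert-butyldimethylsilyloxy)benzylmagnesium chloride | Cl[Mg]Cc1cc(O[Si](C)(C)C(C)(C)C)c(O[Si](C)(C)C(C)(C)C)c(Br)c1Br | intermediate (not isolated)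
10 | bis[2-bromo-3-(chloromagnesio)-4,5-bis(tert-butyldimethylsilyloxy)benzyl] ether | O(Cc1cc(O[Si](C)(C)C(C)(C)C)c(O[Si](C)(C)C(C)(C)C)c([Mg]Cl)c1Br)Cc1cc(O[Si](C)(C)C(C)(C)C)c(O[Si](C)(C)C(C)(C)C)c([Mg]Cl)c1Br | intermediate (not isolated)
11 | bis[4,5-bis(tert-butyldimethylsilyloxy)-2,3-didehydrobenzyl] ether (aryne stage drawn for both rings; the two arynes are expected to form and react one after the other) | O(CC1=CC(O[Si](C)(C)C(C)(C)C)=C(O[Si](C)(C)C(C)(C)C)C#C1)CC1=CC(O[Si](C)(C)C(C)(C)C)=C(O[Si](C)(C)C(C)(C)C)C#C1 | intermediate (not isolated)
12 | bis{3-(chloromagnesio)-2-[2,3-dibromo-4,5-bis(tert-butyldimethylsilyloxy)benzyl]-4,5-bis(tert-butyldimethylsilyloxy)benzyl} ether | O(Cc1cc(O[Si](C)(C)C(C)(C)C)c(O[Si](C)(C)C(C)(C)C)c([Mg]Cl)c1Cc1cc(O[Si](C)(C)C(C)(C)C)c(O[Si](C)(C)C(C)(C)C)c(Br)c1Br)Cc1cc(O[Si](C)(C)C(C)(C)C)c(O[Si](C)(C)C(C)(C)C)c([Mg]Cl)c1Cc1cc(O[Si](C)(C)C(C)(C)C)c(O[Si](C)(C)C(C)(C)C)c(Br)c1Br | intermediate (not isolated)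
13 | bis{3-bromo-2-[2,3-dibromo-4,5-bis(tert-butyldimethylsilyloxy)benzyl]-4,5-bis(tert-butyldimethylsilyloxy)benzyl} ether | O(Cc1cc(O[Si](C)(C)C(C)(C)C)c(O[Si](C)(C)C(C)(C)C)c(Br)c1Cc1cc(O[Si](C)(C)C(C)(C)C)c(O[Si](C)(C)C(C)(C)C)c(Br)c1Br)Cc1cc(O[Si](C)(C)C(C)(C)C)c(O[Si](C)(C)C(C)(C)C)c(Br)c1Cc1cc(O[Si](C)(C)C(C)(C)C)c(O[Si](C)(C)C(C)(C)C)c(Br)c1Br | intermediate
14 | bis[3-bromo-2-(2,3-dibromo-4,5-dihydroxybenzyl)-4,5-dihydroxybenzyl] ether | Oc1cc(Cc2c(COCc3cc(O)c(O)c(Br)c3Cc3cc(O)c(O)c(Br)c3Br)cc(O)c(O)c2Br)c(Br)c(Br)c1O | target

## Step count and least certain steps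

Total: 8 steps. Longest linear sequence: 7 steps (steps 1, 2, 3, 5, 6, 7, 8); step 4 is the branch to the core 6.

**Step 7 (key step, proposed new method).** The following processes are the most likely to go wrong:
- Wurtz coupling and magnesium insertion into ring bromides while 9 is formed.
- Addition of the aryl Grignard species to the aryne in place of 9, which gives oligomers.
- Halogen–magnesium scrambling onto ring B at the temperature needed for the elimination, which opens unwanted aryne channels.
- Partial addition at C3.

The fallback uses known chemistry, sets out from 8 and 4 and comes back at 13. Chloride 8 is treated under Barbier conditions (Mg, pinacolborane, THF, rt), where the benzylic magnesium species is trapped as it forms. This should give 2-[2,3-dibromo-4,5-bis(tert-butyldimethylsilyloxy)benzyl]-4,4,5,5-tetramethyl-1,3,2-dioxaborolane F1. A Suzuki–Miyaura coupling of F1 with aldehyde 4 (PdCl2(dppf), K3PO4, toluene/H2O, 70 °C) should take place at the C2–Br bond. This is the only C–Br bond ortho to the formyl group and so the one most prone to oxidative addition to zerovalent palladium. The product would be 3-bromo-2-[2,3-dibromo-4,5-bis(tert-butyldimethylsilyloxy)benzyl]-4,5-bis(tert-butyldimethylsilyloxy)benzaldehyde F2. The reductive homo-etherification of step 4 (Et3SiH, BiBr3, MeCN), applied to F2, then gives 13.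

**Step 4.** Over-reduction of the benzylic C–O bond, stalling at the stage of 5, or loss of silyl groups through adventitious HBr may occur, because the oxocarbenium ion is hindered by the ortho bromine. The fallback sets out from 7 and 8 and comes back at 6. Alcohol 7 is alkylated with chloride 8 under silver assistance (AgOTf, 2,6-di-tert-butylpyridine, CH2Cl2, 0 °C), an etherification that needs neither a silane nor an alkoxide. No new compound is made on this way.

**Step 8.** Elimination of the benzylic alkoxide from a C4 phenoxide (p-quinone methide formation), solvolysis of the ether, and autoxidation of the free catechols may occur, because eight phenoxides are released in sequence. The fallback sets out from 13 and comes back at 14. The silyl groups are exchanged for acetyl groups in one pot (CsF, Ac2O, DMF, rt), so each phenoxide is acetylated as it is released. This gives the octaacetate bis[3-bromo-2-(2,3-dibromo-4,5-diacetoxybenzyl)-4,5-diacetoxybenzyl] ether F3, which can be purified as a stable compound. Hydrazinolysis (N2H4·H2O, THF, 0 °C, degassed, pH 4 work-up) then frees 14 under nearly neutral conditions.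

## Further compounds

F1 | step 7 | 2-[2,3-dibromo-4,5-bis(tert-butyldimethylsilyloxy)benzyl]-4,4,5,5-tetramethyl-1,3,2-dioxaborolane | CC1(C)OB(Cc2cc(O[Si](C)(C)C(C)(C)C)c(O[Si](C)(C)C(C)(C)C)c(Br)c2Br)OC1(C)C
F2 | step 7 | 3-bromo-2-[2,3-dibromo-4,5-bis(tert-butyldimethylsilyloxy)benzyl]-4,5-bis(tert-butyldimethylsilyloxy)benzaldehyde | O=Cc1cc(O[Si](C)(C)C(C)(C)C)c(O[Si](C)(C)C(C)(C)C)c(Br)c1Cc1cc(O[Si](C)(C)C(C)(C)C)c(O[Si](C)(C)C(C)(C)C)c(Br)c1Br
F0 | step 4 | none | none
F3 | step 8 | bis[3-bromo-2-(2,3-dibromo-4,5-diacetoxybenzyl)-4,5-diacetoxybenzyl] ether | CC(=O)Oc1cc(Cc2c(COCc3cc(OC(C)=O)c(OC(C)=O)c(Br)c3Cc3cc(OC(C)=O)c(OC(C)=O)c(Br)c3Br)cc(OC(C)=O)c(OC(C)=O)c2Br)c(Br)c(Br)c1OC(C)=O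
A1 | alternative 1 | (2,3-dibromo-4,5-dimethoxyphenyl)methanol | OCc1cc(OC)c(OC)c(Br)c1Br
A2 | alternative 1 | 3-bromo-4,5-dimethoxybenzyl acetate | CC(=O)OCc1cc(OC)c(OC)c(Br)c1
A3 | alternative 1 | [3-bromo-2-(2,3-dibromo-4,5-dimethoxybenzyl)-4,5-dimethoxyphenyl]methanol | OCc1cc(OC)c(OC)c(Br)c1Cc1cc(OC)c(OC)c(Br)c1Br
A4 | alternative 1 | 3-bromo-2-(2,3-dibromo-4,5-dimethoxybenzyl)-4,5-dimethoxybenzyl bromide | BrCc1cc(OC)c(OC)c(Br)c1Cc1cc(OC)c(OC)c(Br)c1Br
A5 | alternative 1 | bis[3-bromo-2-(2,3-dibromo-4,5-dimethoxybenzyl)-4,5-dimethoxybenzyl] ether | COc1cc(Cc2c(COCc3cc(OC)c(OC)c(Br)c3Cc3cc(OC)c(OC)c(Br)c3Br)cc(OC)c(OC)c2Br)c(Br)c(Br)c1OC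
A6 | alternative 2 | bis[3-bromo-2-iodo-4,5-bis(tert-butyldimethylsilyloxy)benzyl] ether | O(Cc1cc(O[Si](C)(C)C(C)(C)C)c(O[Si](C)(C)C(C)(C)C)c(Br)c1I)Cc1cc(O[Si](C)(C)C(C)(C)C)c(O[Si](C)(C)C(C)(C)C)c(Br)c1I
A7 | alternative 2 | 2,3-dibromo-4,5-bis(tert-butyldimethylsilyloxy)benzylzinc chloride | Cl[Zn]Cc1cc(O[Si](C)(C)C(C)(C)C)c(O[Si](C)(C)C(C)(C)C)c(Br)c1Br
A8 | alternative 3 | 2,3-dibromo-4,5-dihydroxybenzyl alcohol | OCc1cc(O)c(O)c(Br)c1Br
A9 | alternative 3 | 3-bromo-4,5-dihydroxybenzyl alcohol | OCc1cc(O)c(O)c(Br)c1
A10 | alternative 3 | 3-bromo-2-(2,3-dibromo-4,5-dihydroxybenzyl)-4,5-dihydroxybenzyl alcohol | OCc1cc(O)c(O)c(Br)c1Cc1cc(O)c(O)c(Br)c1Br
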